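**Flat target.** Early in the south run the target reached 4.9% by 8.00 min and then stayed flat within the scatter, while the over-reaction product climbed to 27.0% at 50.0 min.

the same everywhere: starting material 0.044 M; catalyst 0.88 mM; added ligand 2.1 mM
- south: reagent 0.20 M; protic impurity 8.8 mM; temperature 110 °C; run made earlier
- midnight: reagent 0.132 M; protic impurity 8.80 mM; temperature 110 °C; time 4.0 h
- autumn: reagent 0.132 M; protic impurity 8.80 mM; temperature 70 °C; time 4.0 h
- summer: reagent 0.132 M; protic impurity 8.80 mM; temperature 90 °C; time 4.0 h

south run (percent of the starting material charged)

| time / min | target / % | over-reaction product / % |
|---|---|---|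
| 2.50 | 1.7 | 1.0 |
| 8.00 | 4.9 | 4.6 |
| 15.0 | 5.0 | 7.8 |
| 20.0 | 3.3 | 11.6 |
| 30.0 | 3.5 | 16.5 |
| 40.0 | 4.9 | 21.0 |
| 50.0 | 4.5 | 27.0 |

(scatter of a reading: 1 percentage point)

- the flask that comes out highest in share of target in all that became target or over-reaction product, or "all alike" when all lie within 1.5 percentage points (midnight / autumn / summer / all alike)
- share of target in all that became target or over-reaction product, midnight
- share of target in all that became target or over-reaction product, autumn
- share of target in all that became target or over-reaction product, summer

- the numbers in the tables scatter with a standard deviation of 1 percentage point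
- on the list of suspects stand: starting material + protic impurity -> quenched substrate; catalyst + added ligand <-> idle complex; reagent + catalyst + target -> catalyst + over-reaction product; starting material + reagent + catalyst <-> target + catalyst
- the earlier runs do not show what temperature does; that part of a forecast is a guess

**Bench rule.** A flat intermediate is used about as fast as it is made, so I took [target] as a fixed fraction of [starting material]. Reagent and catalyst stand in both suspected steps and cancel. Letting the protic impurity take its whole charge, 80.0% of the starting material stayed for the main route. With [starting material] taken as that minus the two products, the last 5 south readings gave 0.0719 for [target]/[starting material], the plateau ratio. Both products together fill what has left that main-route portion, so the share of target (the selectivity) is the plateau ratio times [starting material], divided by the main-route portion minus [starting material].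

**Midnight reckoned.** On that balance the south readings put [starting material] at 67.2% at 15.0 min and 48.5% at 50.0 min, and integrating the first-order rate between them gave a pseudo-first-order constant of 0.00932 min⁻¹. Scaled to the reagent of midnight, it became 0.00615 min⁻¹. Over 4.0 h, with reagent held at its charge, I reckoned 18.3% starting material for midnight, and from it a share of 2.13%.

**The border.** The rule needs the target at its plateau, which it approaches on the scale of one target lifetime, the plateau ratio over that constant: I reckoned 11.7 min in midnight. The asked time is 20.5 such lifetimes, so midnight lay well inside. The earlier runs do not show what temperature does, so I reckoned nothing for autumn and summer.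

**The forecast.** It named autumn, with 4.5% for midnight, 38% for autumn and 14% for summer: "At low conversion the over-reaction product has had less time to accumulate." Its midnight share stood above mine.

**The result.** Autumn came out highest at 43.0%, with 72.5% starting material left and 4.33% over-reaction product; summer gave 12.3% and midnight 3.14%.

    starting material + protic impurity → quenched substrate (k = 0.0950 M⁻¹ s⁻¹, Ea = 61.0 kJ mol⁻¹)
    catalyst + added ligand ⇌ idle complex (K = 390 M⁻¹, k = 8.10 M⁻¹ s⁻¹, Ea = 40.0 kJ mol⁻¹, ΔH = −54.0 kJ mol⁻¹)
    reagent + catalyst + target → catalyst + over-reaction product (k = 22.0 M⁻² s⁻¹, Ea = 39.0 kJ mol⁻¹)
    starting material + reagent + catalyst ⇌ target + catalyst, rate k4*[starting material]*[reagent]*[catalyst] forward; the back reaction follows from the equilibrium constant (K = 6.70 M⁻¹, k = 1.80 M⁻² s⁻¹, Ea = 51.0 kJ mol⁻¹, ΔH = 6.00 kJ mol⁻¹)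
    (constants at 110 °C)

**Neighbour flask.** Midnight held 23.4% starting material at 4.00 h, and the plateau ratio turned that into 2.97% against 3.14%. Its neighbour, charged with 0.0084 M of added ligand, kept 24.9% of its catalyst free against 59.5% in midnight and held 43.9% starting material at 4.00 h. The same reckoning gave 8.74% for that neighbour, and the flask gave 9.53%.

(The readings are calculated for substances that don't exist.)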